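The eleven-membered ring (humulane numbering: C1H2, C2=C3(Me), C4, C5, C6=C7(Me), C8, C9–O, C10, C11Me2) is read as a caryophyllane opened at C2–C10: with that bond in place it is a nine-membered ring fused to a gem-dimethylcyclobutane (C1, C2, C10, C11). Commercial (−)-caryophyllene oxide is such a precursor. One cobalt-hydride radical isomerisation cuts C2–C10, enlarges the nine-membered ring by two carbons (C1, C11) and forms both the C2=C3 and the C9=C10 alkenes. The latter is the handle for the C9 oxygen; the C6–C7 epoxide masks the third alkene and makes the C9 epimers separable. Hydroboration, deoxygenation, acylation and Suzuki coupling finish the route.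

Key step: step 1

Assumption: (Z)-3-iodoacrylic acid (6) is taken as a catalogue compound; the humulane numbers given above are used for the ring atoms of every compound.

Step 1
Reactants: 1 (−)-caryophyllene oxide [(1R,4R,6R,10S)-4,12,12-trimethyl-9-methylidene-5-oxatricyclo[8.2.0.0(4,6)]dodecane; trans-fused gem-dimethylcyclobutane on a nine-membered ring that carries the exocyclic methylene on C3 and the trans C6–C7 epoxide]
Product: 2 humulene 6,7-epoxide [(1R,3E,7E,11R)-1,5,5,8-tetramethyl-12-oxabicyclo[9.1.0]dodeca-3,7-diene]
Conditions: (tBu4-salen)CoCl (cat.; tBu4-salen = N,N'-bis(3,5-di-tert-butylsalicylidene)ethylenediamine dianion), PhSiH3 (cat.), benzene, rt, Ar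
Reagents that add atoms: none
Why: Phenylsilane turns the cobalt chloride into a trivalent cobalt hydride, which transfers a hydrogen atom to the exocyclic CH2 on C3 and so gives the tertiary C3 radical, a cyclobutylcarbinyl radical. β-Scission of the ring-fusion bond C2–C10 then forms the C2=C3 alkene and a secondary C10 radical, from which divalent cobalt takes the C9 hydrogen atom back, forming the C9=C10 alkene and the hydride again, so that the reaction is a net isomerisation. The closest known reaction type is the cobalt–salen/silane hydrogen-atom-transfer isomerisation of 1,1-disubstituted alkenes in its retro-cycloisomerisation mode, in which a strained ring next to the radical is opened. No ring is closed: the nine-membered ring becomes the eleven-membered ring because the bond it shares with the cyclobutane is cut, which brings C1 and C11 into the large ring. No stereocentre is created, the epoxide centres C6 and C7 are untouched and the two ring-fusion centres disappear; the E geometry at C2=C3 should follow from the trans ring fusion (the reverse of the closure of an E alkene onto C10 that builds this ring system), and that at C9=C10 from the preference of the large ring for a trans 1,2-disubstituted alkene. The step needs hydrogen-atom transfer to the methylene group only (it is the sole alkene of 1, and the neutral catalyst should leave the epoxide alone), cleavage of C2–C10 and not of C1–C2 (secondary versus primary radical) and ring opening that outruns hydrogen return, all of which the strained trans-fused four-membered ring secures.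

Step 2
Reactants: 2 humulene 6,7-epoxide
Product: 4 (9S)-9-hydroxy-9,10-dihydrohumulene 6,7-epoxide [(1R,3S,7E,11R)-1,5,5,8-tetramethyl-12-oxabicyclo[9.1.0]dodec-7-en-3-ol], via C9-disiamylboryl adduct 3 (not isolated)
Conditions: disiamylborane (from BH3·THF and 2-methylbut-2-ene), THF, 0 °C to rt; then NaOH, H2O2, 0 °C; chromatographic separation of the C9 epimers
Reagents that add atoms: hydrogen peroxide, OO (the hydroxyl oxygen of 4); disiamylborane, CC(C)C(C)BC(C)C(C)C (boron and its two alkyl groups, present in 3 only)
Why: Hydroboration–oxidation with a hindered dialkylborane should take the 1,2-disubstituted C9=C10 alkene and leave the trisubstituted C2=C3 alkene and the epoxide alone, boron goes to C9, away from the quaternary C11, and alkaline peroxide replaces boron by hydroxyl with retention; the C9 stereocentre arises by attack on the outer face of the alkene, a selectivity that cannot be predicted with confidence and is not relied upon, because the fixed epoxide centres make the two C9 epimers diastereomers, from which the (9S) alcohol 4 is isolated by chromatography.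

Step 3
Reactants: 4 (9S)-9-hydroxy-9,10-dihydrohumulene 6,7-epoxide
Product: 5 (1S,3E,7E)-3,7,10,10-tetramethylcycloundeca-3,7-dien-1-ol [(9S)-humula-2,6-dien-9-ol]
Conditions: [HB(3,5-Me2pz)3]ReO3 (cat.; pz = pyrazol-1-yl), PPh3, benzene, 80 °C
Reagents that add atoms: none
Why: Rhenium-catalysed oxygen-atom transfer from the epoxide to triphenylphosphine (a pentavalent oxorhenium species takes up the epoxide as a rhenium diolate, which cyclo-reverts) is stereospecific with retention, so the trans epoxide should return the (E)-C6=C7 alkene, while the neutral, coordinatively saturated catalyst spares the free alcohol and the C2=C3 alkene and C9 is not touched.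

Step 4
Reactants: 5 (1S,3E,7E)-3,7,10,10-tetramethylcycloundeca-3,7-dien-1-ol; 6 (Z)-3-iodoacrylic acid [(2Z)-3-iodoprop-2-enoic acid]
Product: 7 (1S,3E,7E)-3,7,10,10-tetramethylcycloundeca-3,7-dien-1-yl (2Z)-3-iodoprop-2-enoate
Conditions: DCC, DMAP (cat.), CH2Cl2, 0 °C
Reagents that add atoms: none
Why: Steglich esterification acylates the secondary alcohol at oxygen, so the C9–O bond is not broken and C9 keeps its (S) configuration, and at 0 °C with little DMAP the (Z)-iodoalkene should keep its geometry.

Step 5
Reactants: 7 (1S,3E,7E)-3,7,10,10-tetramethylcycloundeca-3,7-dien-1-yl (2Z)-3-iodoprop-2-enoate; 8 (4-hydroxyphenyl)boronic acid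
Product: 9 (1S,3E,7E)-3,7,10,10-tetramethylcycloundeca-3,7-dien-1-yl (2Z)-3-(4-hydroxyphenyl)prop-2-enoate (target)
Conditions: Pd(PPh3)4 (cat.), K2CO3, THF/H2O, rt to 40 °C
Reagents that add atoms: none
Why: Suzuki–Miyaura coupling, in which oxidative addition of zerovalent palladium into the vinyl C–I bond, transmetalation and reductive elimination all go with retention, should give the (Z)-4-hydroxycinnamate directly, and the free phenol, the secondary ester and the two trisubstituted alkenes tolerate aqueous carbonate at this temperature.

Compound list
1 | (−)-caryophyllene oxide, (1R,4R,6R,10S)-4,12,12-trimethyl-9-methylidene-5-oxatricyclo[8.2.0.0(4,6)]dodecane | C[C@@]12CC[C@@H]3[C@H](CC3(C)C)C(=C)CC[C@H]1O2 | starting material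
2 | humulene 6,7-epoxide, (1R,3E,7E,11R)-1,5,5,8-tetramethyl-12-oxabicyclo[9.1.0]dodeca-3,7-diene | C[C@@]12C/C=C/C(C)(C)C/C=C(C)/CC[C@H]1O2 | intermediate
3 | C9-disiamylboryl adduct, bis(3-methylbutan-2-yl)[(1R,3S,7E,11R)-1,5,5,8-tetramethyl-12-oxabicyclo[9.1.0]dodec-7-en-3-yl]borane (siamyl stereocentres undefined) | C[C@@]12C[C@@H](B(C(C)C(C)C)C(C)C(C)C)CC(C)(C)C/C=C(C)/CC[C@H]1O2 | intermediate (not isolated)
4 | (1R,3S,7E,11R)-1,5,5,8-tetramethyl-12-oxabicyclo[9.1.0]dodec-7-en-3-ol | C[C@@]12C[C@@H](O)CC(C)(C)C/C=C(C)/CC[C@H]1O2 | intermediate
5 | (1S,3E,7E)-3,7,10,10-tetramethylcycloundeca-3,7-dien-1-ol | C/C1=C\CC(C)(C)C[C@H](O)C/C(C)=C/CC1 | intermediate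
6 | (Z)-3-iodoacrylic acid, (2Z)-3-iodoprop-2-enoic acid | OC(=O)/C=C\I | starting material
7 | (1S,3E,7E)-3,7,10,10-tetramethylcycloundeca-3,7-dien-1-yl (2Z)-3-iodoprop-2-enoate | C/C1=C\CC(C)(C)C[C@H](OC(=O)/C=C\I)C/C(C)=C/CC1 | intermediate
8 | (4-hydroxyphenyl)boronic acid | OB(O)c1ccc(O)cc1 | starting material
9 | (1S,3E,7E)-3,7,10,10-tetramethylcycloundeca-3,7-dien-1-yl (2Z)-3-(4-hydroxyphenyl)prop-2-enoate | C/C1=C\CC(C)(C)C[C@H](OC(=O)/C=C\c2ccc(O)cc2)C/C(C)=C/CC1 | target

Total step count: 5. Longest linear sequence: 5 steps (1 → 2 → 4 → 5 → 7 → 9).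

Steps most likely to fail

Step 2. The outer-face attack of the borane on the flexible ring may show poor or reversed facial selectivity, so that most of the material ends up as the other C9 epimer. The fallback sets out from 2 and changes the way C9 is fixed, from retention to inversion. The hydroboration is run as before, and the epimer that the main line discards, (1R,3R,7E,11R)-1,5,5,8-tetramethyl-12-oxabicyclo[9.1.0]dodec-7-en-3-ol F1, is carried through the rhenium/phosphine deoxygenation to (1R,3E,7E)-3,7,10,10-tetramethylcycloundeca-3,7-dien-1-ol F2. Mitsunobu esterification of F2 with 6 (PPh3, DIAD, THF, 0 °C) inverts C9 by SN2 displacement of the oxyphosphonium group and comes back to the route at 7, so either epimer leads to the same ester.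

Step 1. The epoxide may be opened by Lewis-acidic cobalt species (transannular cyclisation) during a ring opening that has to compete with hydrogen return to cobalt. The fallback sets out from 1 and moves the ring expansion to an epoxide-free substrate. Oxygen-atom transfer to PPh3 under the rhenium catalysis of step 3 should give (−)-β-caryophyllene F3 (also sold as such). The same cobalt-hydride isomerisation is then run on this hydrocarbon, where a higher temperature can be used to favour β-scission, and should give α-humulene F4. Shi epoxidation (fructose-derived ketone catalyst, KHSO5 triple salt, K2CO3, MeCN/H2O, 0 °C) then takes the most electron-rich alkene, C6=C7. The D-fructose-derived ketone is expected, by the spiro transition-state model, to give the (6R,7R) epoxide, which is the return to the route at 2.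

Step 3. Oxygen-atom transfer from the hindered trisubstituted epoxide may be slow, and the free hydroxyl may bind the rhenium catalyst, so that prolonged heating erodes the alkene geometry or the material. The fallback sets out from 4 and uses a protecting group and a stoichiometric reductant. Silylation (TBSCl, imidazole, DMF) should give tert-butyl(dimethyl){[(1R,3S,7E,11R)-1,5,5,8-tetramethyl-12-oxabicyclo[9.1.0]dodec-7-en-3-yl]oxy}silane F5. Deoxygenation with lower-valent tungsten chloride (WCl6, n-BuLi, THF, −78 °C to rt), which also goes with retention and tolerates alkenes, should give tert-butyl(dimethyl){[(1S,3E,7E)-3,7,10,10-tetramethylcycloundeca-3,7-dien-1-yl]oxy}silane F6. Desilylation (TBAF, THF) comes back to the route at 5.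

Further compounds
F1 | step 2 | (1R,3R,7E,11R)-1,5,5,8-tetramethyl-12-oxabicyclo[9.1.0]dodec-7-en-3-ol | C[C@@]12C[C@H](O)CC(C)(C)C/C=C(C)/CC[C@H]1O2
F2 | step 2 | (1R,3E,7E)-3,7,10,10-tetramethylcycloundeca-3,7-dien-1-ol | C/C1=C\CC(C)(C)C[C@@H](O)C/C(C)=C/CC1
F3 | step 1 | (−)-β-caryophyllene, (1R,4E,9S)-4,11,11-trimethyl-8-methylidenebicyclo[7.2.0]undec-4-ene | C/C1=C\CCC(=C)[C@H]2CC(C)(C)[C@@H]2CC1
F4 | step 1 | α-humulene, (1E,4E,8E)-2,6,6,9-tetramethylcycloundeca-1,4,8-triene | C/C1=C\CC(C)(C)/C=C/C/C(C)=C/CC1
F5 | step 3 | tert-butyl(dimethyl){[(1R,3S,7E,11R)-1,5,5,8-tetramethyl-12-oxabicyclo[9.1.0]dodec-7-en-3-yl]oxy}silane | C[C@@]12C[C@@H](O[Si](C)(C)C(C)(C)C)CC(C)(C)C/C=C(C)/CC[C@H]1O2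
F6 | step 3 | tert-butyl(dimethyl){[(1S,3E,7E)-3,7,10,10-tetramethylcycloundeca-3,7-dien-1-yl]oxy}silane | C/C1=C\CC(C)(C)C[C@H](O[Si](C)(C)C(C)(C)C)C/C(C)=C/CC1
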